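**Plan**

1. Numbering: the core ring is C1–C6 of the cyclohexa-2,4-dien-1-one (C2 acyl, C4 side chain, C6 diprenyl); the side chain is C1' (CH2), the cyclopentane is C2'–C6' (C3' carbinol, C6' bearing isopropenyl), and C7' is the isopropenyl carbon.
2. Enabling feature: in the cyclopentane (C2', C3', C4', C5', C6') the oxygen on C3' is cis to C1'. Closing bond C2'–C6' from an (E)-2',3'-epoxygeranyl chain therefore needs net retention at C2'. A relay through the nucleophilic core carbon C4, as the spiro cyclopropane (C4, C1', C2'), gives this by double inversion.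
3. Retrosynthetic cuts, in order: O–Si at C3'; C2'–C6' (restoring C4–C2'); C4–C2' and then C4–C1' (back to an epoxy iodide and the trione); the two C6–prenyl bonds; the aryl–acyl bond.
4. Forward: phloroglucinol is acylated and gem-diprenylated to the six-membered trione core. The epoxygeranyl unit is joined at C4 and closed to the three-membered ring, which is then exchanged for the five-membered ring; desilylation ends the route.
5. Stereochemistry: C3' and C2' come from Sharpless epoxidation of geraniol with D-(−)-diethyl tartrate, and C2' is inverted in step 5 and again in step 6. C6' is set in the cyclisation transition state, trans to C1' and to the C3' silyloxy group.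

Key step: step 6

Remark: enolised β-triketones are drawn as one tautomer throughout, and 10 is carried as both configurations at the spiro carbon C4, which becomes sp2 in step 6.

**Route**

Step 1
Reactants: 1 geraniol
Product: 2 (2R,3R)-2,3-epoxygeraniol
Conditions: Ti(OiPr)4 (5 mol %), D-(−)-diethyl tartrate (7 mol %), t-BuOOH, 4 Å MS, CH2Cl2, −20 °C
Reagents that add atoms: tert-butyl hydroperoxide, CC(C)(C)OO
Why: Sharpless asymmetric epoxidation is directed by the allylic hydroxyl, so only the 2,3-alkene reacts, and the D-(−)-tartrate ligand should deliver oxygen to the face that gives the (2R,3R)-epoxide, fixing C3' for good and C2' provisionally.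

Step 2
Reactants: 2 (2R,3R)-2,3-epoxygeraniol
Product: 3 (2S,3R)-2-(iodomethyl)-3-methyl-3-(4-methylpent-3-en-1-yl)oxirane
Conditions: PPh3, I2, imidazole, CH2Cl2, 0 °C, dark; used without storage
Reagents that add atoms: iodine, II
Why: Appel-type iodination converts the primary alcohol through its alkoxyphosphonium ion by SN2 at C1 and leaves both epoxide carbons untouched (the C2 descriptor changes only because iodine raises the CIP priority of C1).

Step 3
Reactants: 4 phloroglucinol; 5 isobutyryl chloride
Product: 6 phlorisobutyrophenone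
Conditions: AlCl3, nitrobenzene, 0 → 65 °C; aq. HCl
Reagents that add atoms: none
Why: Friedel–Crafts C-acylation of the very electron-rich arene should stop at the mono-ketone because the chelated acyl group deactivates the ring.

Step 4
Reactants: 6 phlorisobutyrophenone; 7 prenyl bromide (2 equiv)
Product: 8 3,5-dihydroxy-2-isobutyryl-6,6-diprenylcyclohexa-2,4-dien-1-one
Conditions: NaOMe (2 equiv), MeOH, −10 → 0 °C; chromatographic separation from the 3,5-diprenyl and triprenyl isomers
Reagents that add atoms: none
Why: in a protic medium the phenoxide of an acylphloroglucinol is alkylated at carbon by the allylic bromide, and the second prenyl group can enter the already prenylated carbon with loss of aromaticity (alkylative dearomatisation), giving the gem-diprenyl trione as one separable component.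

Step 5
Reactants: 8 gem-diprenyl trione; 3 epoxygeranyl iodide
Product: 10 spirocyclopropyl trione triethylsilyl ether (1R; side chain 2R; both spiro epimers), via C-alkylated epoxide 9 (not isolated)
Conditions: LiHMDS (2.1 equiv), THF, −78 °C; 3, −78 → 0 °C; then LiHMDS (1.1 equiv), Et3SiCl (1.5 equiv), −78 → 0 °C; aq. NH4Cl
Reagents that add atoms: chlorotriethylsilane, CC[Si](Cl)(CC)CC
Why: the dilithium dianion of 8 should be alkylated at its most basic carbon C4 by the soft primary iodide, and the re-formed C4 enolate then opens the neighbouring epoxide 3-exo-tet at C2' with inversion (the known cyclopropane-forming cyclisation of γ,δ-epoxy stabilised carbanions, as with malonate and epichlorohydrin), so that C2' is fixed by the Sharpless epoxide while C3' keeps its configuration and its alkoxide is silylated at once and cannot displace the enolate again.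

Step 6
Reactants: 10 spirocyclopropyl trione triethylsilyl ether
Product: 11 triethylsilyl ether of the target
Conditions: Sc(OTf)3 (1.2 equiv), 2,6-di-tert-butyl-4-methylpyridine (1.5 equiv), CH2Cl2/(CF3)2CHOH 4:1, −20 °C → rt; pH 4 citrate buffer
Reagents that add atoms: none
Why: Proposed new method: scandium bound at the acyl/ring-carbonyl chelate site, with hexafluoroisopropanol hydrogen-bonded to the second flanking carbonyl, polarises the C4–C2' bond of the spiro-activated cyclopropane; the C6'=C7' alkene attacks C2' from the rear while C4 leaves as the delocalised enolate of a vinylogous acid, and the tertiary C7' cation loses a methyl proton to the hindered pyridine (or to the enolate oxygen) to give the isopropenyl group, a formal intramolecular homo-ene reaction. The closest known reaction types are Lewis-acid-promoted homo-conjugate additions of π-nucleophiles to cyclopropane-1,1-dicarbonyl compounds and epoxide-initiated cation–olefin cyclisations. The cyclopentane (C2', C3', C4', C5', C6') closes 5-exo-tet with respect to the breaking C2'–C4 bond. C2' is inverted stereospecifically (R to S) because the tethered alkene can reach only the face opposite C4, and C6' is set in an envelope transition state that places the cationic C7' arm trans to both the C1' arm and the C3' silyloxy group. The step needs attack at C2' instead of attack at C1' (six-membered mode) or ring expansion by a carbonyl oxygen: the shorter tether and the more substituted C2' favour the five-membered mode, the carbonyl oxygens and the prenyl alkenes sit on the leaving-group side and cannot reach the rear of C2', and non-nucleophilic counter-ions, the buffered medium and the silyl cap on the C3' oxygen are meant to exclude halide relay, acid-induced prenyl cyclisation and re-closure to the epoxide.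

Step 7
Reactants: 11 triethylsilyl ether of the target
Product: 12 CNP0290578.2 (target)
Conditions: HF·pyridine, pyridine, THF, 0 °C → rt
Reagents that add atoms: none
Why: buffered fluoride cleaves the tertiary Si–O bond without acid strong enough to ionise the tertiary alcohol or to add the enol oxygens to the alkenes, so no stereocentre is touched.

**Compound list**

1 | geraniol, (2E)-3,7-dimethylocta-2,6-dien-1-ol | CC(C)=CCC/C(C)=C/CO | starting material
2 | (2R,3R)-2,3-epoxygeraniol, [(2R,3R)-3-methyl-3-(4-methylpent-3-en-1-yl)oxiran-2-yl]methanol | OC[C@H]1O[C@]1(C)CCC=C(C)C | intermediate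
3 | (2S,3R)-2-(iodomethyl)-3-methyl-3-(4-methylpent-3-en-1-yl)oxirane (same spatial arrangement as 2) | IC[C@H]1O[C@]1(C)CCC=C(C)C | intermediate
4 | phloroglucinol, benzene-1,3,5-triol | Oc1cc(O)cc(O)c1 | starting material
5 | isobutyryl chloride, 2-methylpropanoyl chloride | CC(C)C(Cl)=O | starting material
6 | phlorisobutyrophenone, 2-methyl-1-(2,4,6-trihydroxyphenyl)propan-1-one | CC(C)C(=O)c1c(O)cc(O)cc1O | intermediate
7 | prenyl bromide, 1-bromo-3-methylbut-2-ene | CC(C)=CCBr | starting material
8 | 3,5-dihydroxy-2-(2-methylpropanoyl)-6,6-bis(3-methylbut-2-en-1-yl)cyclohexa-2,4-dien-1-one | CC(C)C(=O)C1=C(O)C=C(O)C(CC=C(C)C)(CC=C(C)C)C1=O | intermediate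
9 | 3,5-dihydroxy-2-(2-methylpropanoyl)-4-{[(2R,3R)-3-methyl-3-(4-methylpent-3-en-1-yl)oxiran-2-yl]methyl}-6,6-bis(3-methylbut-2-en-1-yl)cyclohexa-2,4-dien-1-one (formed in the flask, not isolated) | CC(C)C(=O)C1=C(O)C(C[C@H]2O[C@]2(C)CCC=C(C)C)=C(O)C(CC=C(C)C)(CC=C(C)C)C1=O | intermediate
10 | (1R)-6-hydroxy-5-(2-methylpropanoyl)-7,7-bis(3-methylbut-2-en-1-yl)-1-[(2R)-6-methyl-2-(triethylsilyloxy)hept-5-en-2-yl]spiro[2.5]oct-5-ene-4,8-dione, spiro carbon C3 as both epimers | CC(C)=CCC[C@@](C)(O[Si](CC)(CC)CC)[C@@H]1CC12C(=O)C(C(=O)C(C)C)=C(O)C(CC=C(C)C)(CC=C(C)C)C2=O | intermediate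
11 | 3,5-dihydroxy-2-(2-methylpropanoyl)-4-{[(1S,2R,5R)-2-methyl-5-(prop-1-en-2-yl)-2-(triethylsilyloxy)cyclopentyl]methyl}-6,6-bis(3-methylbut-2-en-1-yl)cyclohexa-2,4-dien-1-one | C=C(C)[C@@H]1CC[C@@](C)(O[Si](CC)(CC)CC)[C@H]1CC1=C(O)C(CC=C(C)C)(CC=C(C)C)C(=O)C(C(=O)C(C)C)=C1O | intermediate
12 | CNP0290578.2, 3,5-dihydroxy-4-{[(1S,2R,5R)-2-hydroxy-2-methyl-5-(prop-1-en-2-yl)cyclopentyl]methyl}-2-(2-methylpropanoyl)-6,6-bis(3-methylbut-2-en-1-yl)cyclohexa-2,4-dien-1-one | C=C(C)[C@@H]1CC[C@@](C)(O)[C@H]1CC1=C(O)C(CC=C(C)C)(CC=C(C)C)C(=O)C(C(=O)C(C)C)=C1O | target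

**Step count and risks**

Total steps: 7. Longest linear sequence: 5 steps (phloroglucinol through steps 3, 4, 5, 6, 7; equally geraniol through steps 1, 2, 5, 6, 7).

Steps most likely to fail:

1. Step 6 (proposed new method). The cyclopropane may open along other channels: a 1,3-shift of C2' to a carbonyl oxygen (ring expansion to a fused dihydrofuran), attack of the alkene at C1' to give a cyclohexane, or loss of the silyl group followed by return to the epoxide. It may also stay closed up to the temperature at which the prenyl groups start to add to the enol oxygens. The fallback uses known epoxide–olefin cyclisation, sets out from 8 and returns at 12. Commercial nerol is epoxidised (Ti(OiPr)4, L-(+)-diethyl tartrate, t-BuOOH) to (2S,3R)-2,3-epoxynerol F1, which PPh3/I2/imidazole converts into (2R,3R)-2-(iodomethyl)-3-methyl-3-(4-methylpent-3-en-1-yl)oxirane F2. The dianion of 8 (LiHMDS, THF) is C-alkylated with F2 to give the nerol-derived epoxide 3,5-dihydroxy-2-(2-methylpropanoyl)-4-{[(2S,3R)-3-methyl-3-(4-methylpent-3-en-1-yl)oxiran-2-yl]methyl}-6,6-bis(3-methylbut-2-en-1-yl)cyclohexa-2,4-dien-1-one F3, used at once after a buffered work-up. BF3·OEt2 in CH2Cl2 at −78 °C should then make the C6'=C7' alkene attack C2' of the epoxide with inversion and proton loss from C7'. A single inversion on the Z-epoxide places C1' cis to the C3' hydroxyl, so 12 is reached directly.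

2. Step 5. In the first stage an enolate oxygen may be alkylated in place of C4. In the second stage an enolate oxygen may open the epoxide (5-exo at C2' or 6-endo at C3') faster than C4 does, or the carbon attack may reverse before the alkoxide is silylated. The fallback replaces the epoxide by a leaving group that cannot return, sets out from 8 and returns at 10. Because the leaving oxygen on C2' must then stand where the epoxide oxygen of 3 stands, the nerol series is needed. (2S,3R)-2,3-Epoxynerol F1 (made as in the preceding fallback) is heated with aqueous NaOH in t-BuOH; Payne rearrangement and hydroxide opening at C1 invert C2 and retain C3, giving (2R,3R)-3,7-dimethyloct-6-ene-1,2,3-triol F4. SOCl2/Et3N closes the primary and secondary hydroxyls to the cyclic sulfite (4R)-4-[(2R)-2-hydroxy-6-methylhept-5-en-2-yl]-1,3,2-dioxathiolane 2-oxide F5. Et3SiOTf/2,6-lutidine caps the tertiary hydroxyl to give the silyl ether (4R)-4-[(2R)-6-methyl-2-(triethylsilyloxy)hept-5-en-2-yl]-1,3,2-dioxathiolane 2-oxide F6. A brief oxidation with catalytic RuCl3/NaIO4 at 0 °C gives the cyclic sulfate (4R)-4-[(2R)-6-methyl-2-(triethylsilyloxy)hept-5-en-2-yl]-1,3,2-dioxathiolane 2,2-dioxide F7. Treating 8 with NaH (3 equiv) and F7 in THF should alkylate C4 at the primary carbon and then displace the sulfate monoester at C2' 3-exo-tet with inversion (cyclic-sulfate cyclopropanation, as known for malonates), giving 10.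

3. Step 4. The second prenylation may show poor positional selectivity (the free aromatic carbon in place of the prenylated one), and over-alkylation and O-prenylation may lower the amount of 8 further. The fallback blocks the free carbon, sets out from 6 and returns at 8. N-Bromosuccinimide (1 equiv) gives 1-(3-bromo-2,4,6-trihydroxyphenyl)-2-methylpropan-1-one F8. Prenyl bromide/NaOMe can then place both prenyl groups only on the remaining C–H carbon, giving 4-bromo-3,5-dihydroxy-2-(2-methylpropanoyl)-6,6-bis(3-methylbut-2-en-1-yl)cyclohexa-2,4-dien-1-one F9. Zinc in acetic acid removes the bromine of this enolised 2-bromo-1,3-dione to give 8.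

**Further compounds**

F1 | step 6 | (2S,3R)-2,3-epoxynerol, [(2S,3R)-3-methyl-3-(4-methylpent-3-en-1-yl)oxiran-2-yl]methanol | OC[C@@H]1O[C@]1(C)CCC=C(C)C
F2 | step 6 | (2R,3R)-2-(iodomethyl)-3-methyl-3-(4-methylpent-3-en-1-yl)oxirane | IC[C@@H]1O[C@]1(C)CCC=C(C)C
F3 | step 6 | 3,5-dihydroxy-2-(2-methylpropanoyl)-4-{[(2S,3R)-3-methyl-3-(4-methylpent-3-en-1-yl)oxiran-2-yl]methyl}-6,6-bis(3-methylbut-2-en-1-yl)cyclohexa-2,4-dien-1-one | CC(C)C(=O)C1=C(O)C(C[C@@H]2O[C@]2(C)CCC=C(C)C)=C(O)C(CC=C(C)C)(CC=C(C)C)C1=O
F4 | step 5 | (2R,3R)-3,7-dimethyloct-6-ene-1,2,3-triol | OC[C@@H](O)[C@](C)(O)CCC=C(C)C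
F5 | step 5 | (4R)-4-[(2R)-2-hydroxy-6-methylhept-5-en-2-yl]-1,3,2-dioxathiolane 2-oxide | C1OS(=O)O[C@H]1[C@](C)(O)CCC=C(C)C
F6 | step 5 | (4R)-4-[(2R)-6-methyl-2-(triethylsilyloxy)hept-5-en-2-yl]-1,3,2-dioxathiolane 2-oxide | C1OS(=O)O[C@H]1[C@](C)(O[Si](CC)(CC)CC)CCC=C(C)C
F7 | step 5 | (4R)-4-[(2R)-6-methyl-2-(triethylsilyloxy)hept-5-en-2-yl]-1,3,2-dioxathiolane 2,2-dioxide | C1OS(=O)(=O)O[C@H]1[C@](C)(O[Si](CC)(CC)CC)CCC=C(C)C
F8 | step 4 | 1-(3-bromo-2,4,6-trihydroxyphenyl)-2-methylpropan-1-one | CC(C)C(=O)c1c(O)cc(O)c(Br)c1O
F9 | step 4 | 4-bromo-3,5-dihydroxy-2-(2-methylpropanoyl)-6,6-bis(3-methylbut-2-en-1-yl)cyclohexa-2,4-dien-1-one | CC(C)C(=O)C1=C(O)C(Br)=C(O)C(CC=C(C)C)(CC=C(C)C)C1=O
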